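## The problem

Target 28 is a labdane: a trans-fused decalin (ring A C1–C5/C10, ring B C5–C10) with a 3-methylidenepent-4-enyl chain (C11–C16) on C9, free hydroxyls on C3 and C8, an acetate on C6 and six stereocentres, (3R,5S,6R,8S,9R,10R). C20, the C3 hydroxyl and C17 lie on one face; H5, the C6 acetoxy group, the C8 hydroxyl and the C9 chain lie on the other. The chain is therefore axial, anti to C20 and cis to the C8 oxygen, which is the C9 epimer of what an all-E polyene fold delivers. The quaternary C10 and its neighbour C9 must be set while ring B forms. Once they and C8 exist, C20 and the C4 gem-dimethyl group can steer reagents at C3, C5 and C6, but nothing in an achiral precursor fixes the absolute sense of C10. The 2-substituted buta-1,3-diene polymerises and reacts with boranes, acids and electrophiles, so it must be made late. The tertiary C8 hydroxyl sits 1,4 to C12 and closes to a tetrahydrofuran as soon as C12 carries a leaving group, and the acetate belongs on C6, the more hindered of the two secondary hydroxyls. Two features open the key step. The C8 oxygen and C11 are cis on adjacent carbons, so they can be the two ends of a γ-lactone (O–C8–C9–C11–C12). C6 carries oxygen next to C5, so a C5=C6 alkene, the remnant of an allyl cation spread over C6–C5–C10, is a natural intermediate.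

## Retrosynthesis

**Protecting-group endgame (28 ⇐ 27 ⇐ 26).** The last cuts are the two Si–O bonds at C3 and C8 and the acetyl C–O bond at C6. Acetylating a free 3,6,8-triol would favour the more accessible C3 hydroxyl, so C3 and C8 are silylated when C6 is acylated. The forward steps ask for acylation of one hindered equatorial hydroxyl in 26 and silyl removal from 27 without acetyl migration.

**C12–C13 (26 ⇐ 23 + 25).** This cut removes the fragile diene as a four-carbon Grignard reagent 25, made from chloroprene 24, and leaves the primary iodide 23. A cut at C11–C12 would put the reacting carbon next to the crowded C9, and building C13=C16 by olefination would need an enone beside a free tertiary alcohol. The forward reaction is an sp3–sp2 coupling at an unhindered primary carbon. It requires the C8 oxygen to be masked, otherwise the 8,12-ether forms.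

**Functional-group changes at C12 (23 ⇐ 22 ⇐ 21).** The iodide comes from the primary alcohol 22, which comes from the tris-silyl ether 21 by release of the primary silyl ether only. The forward steps rely on the large rate gap between primary, neopentyl secondary and tertiary triethylsilyl ethers.

**C5–H and C6–O (21 ⇐ 19).** Both bonds are cut together to give the C5=C6 alkene of 19. Carrying the C6 oxygen through ring formation would place an electron-withdrawing group beside the reacting olefin; here the alkene is what the key step leaves behind. The forward hydroboration must add syn, boron on C6, from the face opposite C20.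

**Reduction level and masking (19 ⇐ 18 ⇐ 17).** Triol 18 arises from keto lactone 17 by cutting the acyl C12–O8 bond and reducing C3. One hydride reagent does both, and one silylating agent then masks all three hydroxyls. This makes 17, with only three stereocentres, the true target of the ring construction.

**Key disconnection (17 ⇐ 15).** C9–C10 and C8–O are cut together. This opens ring B and the lactone and leads to hydroxy acid 15, whose only stereocentre is the C6 carbinol that ionisation destroys. Compared with a proton-initiated closure of a C5=C10 alkene, the allyl cation keeps C5=C6 for later oxygenation and offers a planar, prochiral C10 to a chiral counter-anion. The forward step needs face selection at C10, a chair-like closure and anti capture at C8.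

**C5–C6 (15 ⇐ 13 ⇐ 7 + 11).** Cutting the carbinol–ring bond separates a ring-A alkenyl triflate 7 from a Z-configured aldehyde ester 11; ester hydrolysis links 13 to 15. Cutting C6–C7 instead would require an allylic C7 nucleophile, with regiochemistry and olefin geometry at risk. The coupling must add to an enolisable β,γ-unsaturated aldehyde without base and leave a ketone and an ester alone.

**Fragments (7 ⇐ 6 ⇐ 4 ⇐ 2 ⇐ 1; 11 ⇐ 9 ⇐ 8).** Triflate 7 comes from dione 1 by monoketalisation, α-methylation, enol triflation of the only enolisable position and ketal removal. Aldehyde 11 comes from 4-methylanisole 8 by Birch reduction to diene 9 and cleavage of its enol-ether double bond. The Z olefin is inherited from the six-membered ring.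

## Roads not taken

**Alternative 1:** Ring B is cut at C6–C7. In the forward sense a dialkylaluminium chloride activates a C6 aldehyde on a finished ring A, which undergoes a carbonyl-ene reaction with an isopropenyl group on C9 to give the 6-hydroxy-8(17)-methylene decalin A1.
- Merits: Lewis-acid carbonyl-ene closures of six-membered rings are dependable; the C6 hydroxyl arrives equatorial; C5 is already in place, so no hydroboration is needed. In that respect this road is better than the chosen one.
- Weak points: the ene substrate must already hold C5, the quaternary C10 and an exocyclic stereocentre C9, contiguous and in one absolute sense, and the key step adds only C6 to them. The C8 carbinol must then come from hydration of the exocyclic alkene, where C20 and the axial C9 chain compete for control of the face.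
- Comparison: the chosen plan sets C8, C9 and C10 in one step from achiral material and fixes C8 through anti addition, at the price of an unproven catalytic step and a later hydroboration.

**Alternative 2:** The chiral-pool ketone (1S,5S)-verbenone A2 supplies ten carbons. A cuprate adds to its β-carbon (C10) and the enolate is alkylated at C9 with a bromoacetate, giving A3 with both new groups anti to the gem-dimethyl bridge.
- Merits: the absolute configuration is bought, the reactions are well known, and the bridge puts C11 anti to C20 as required. On certainty of absolute stereocontrol this road is better than the chosen one.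
- Weak points: no ring closes in the key step. Ring A must still be made by joining C3 to C4 after a regioselective cyclobutane cleavage, C17 must be added to a hindered enolisable ketone, and C5 and the C6 oxygen are still to come.
- Comparison: the chosen plan closes ring B and the lactone at once and has far fewer skeletal operations after the key step; it has to make up for that by finding a selective catalyst.

**Alternative 3:** An acyclic epoxy dienoic acid with a Z C8=C9 olefin and a C6 silyloxy group is folded by an alkylaluminium dichloride. C4–C5, C9–C10 and C8–O form, giving rings A and B and the cis lactone A4.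
- Merits: one step makes both rings and sets C3, C5, C8, C9 and C10, with C6 carried in. After A4 only the side chain and the acetate remain, a clearly shorter endgame than the chosen one.
- Weak points: the precursor needs an enantiopure epoxide and a matched C6 carbinol, made in separate asymmetric steps, on a long chain with one E and one Z trisubstituted olefin. The allylic C6 oxygen lowers the nucleophilicity of the central olefin, and bicyclisations through a Z olefin tend to stop or turn stepwise.
- Comparison: the chosen plan answers with an achiral precursor assembled in eight steps from three bulk chemicals, with the C6 oxygen used as the trigger and not carried as a deactivating bystander, and with catalytic chirality. It pays with a ketone reduction and a hydroboration after the key step.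

Key step: step 9

Remarks on the chemistry:
- Bicyclic compounds are named on the labdane skeleton with labdane numbering; in the 13,14,15,16-tetranor compounds C9 carries only C11–C12.
- Compounds 4, 13, 14 and 15 are racemic at one carbon, and that centre is erased (4 → 5, 15 → 16) before any lasting stereocentre is set.
- The catalyst of step 9 is a single enantiomer of the acid. Which antipode gives 17 must be found by experiment.

## Route

Step 1
Reactants: 1 2,2-dimethylcyclohexane-1,3-dione
Product: 2 6,6-dimethyl-1,4-dioxaspiro[4.5]decan-7-one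
Conditions: ethylene glycol (1.1 equiv), p-TsOH (cat.), benzene, reflux, Dean–Stark
Reagents that add atoms: ethylene glycol, OCCO
Why: Acid-catalysed ketalisation; the first dioxolane makes the second carbonyl neopentyl on both sides and slow to react, so a limited amount of diol should stop at the monoketal.

Step 2
Reactants: 2 6,6-dimethyl-1,4-dioxaspiro[4.5]decan-7-one
Product: 4 6,6,8-trimethyl-1,4-dioxaspiro[4.5]decan-7-one (racemic), via lithium enolate 3 (not isolated)
Conditions: LiN(iPr)2, THF, −78 °C; MeI, −78 → 0 °C
Reagents that add atoms: iodomethane, CI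
Why: Enolate alkylation; only C8 of the ketone bears α-hydrogens, so one regioisomer is possible and slow addition of the base limits double methylation.

Step 3
Reactants: 4 6,6,8-trimethyl-1,4-dioxaspiro[4.5]decan-7-one (racemic)
Product: 6 6,6,8-trimethyl-1,4-dioxaspiro[4.5]dec-7-en-7-yl trifluoromethanesulfonate, via potassium enolate 5 (not isolated)
Conditions: KN(SiMe3)2, THF, −78 → 0 °C; PhNTf2, 0 °C → rt
Reagents that add atoms: N-phenylbis(trifluoromethanesulfonimide), O=S(=O)(N(c1ccccc1)S(=O)(=O)C(F)(F)F)C(F)(F)F
Why: O-sulfonylation of the single possible enolate gives the tetrasubstituted enol triflate, as is routine for 2,2,6-trimethylcyclohexanones; the methyl-bearing stereocentre of 4 disappears.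

Step 4
Reactants: 6 6,6,8-trimethyl-1,4-dioxaspiro[4.5]dec-7-en-7-yl trifluoromethanesulfonate
Product: 7 2,6,6-trimethyl-5-oxocyclohex-1-en-1-yl trifluoromethanesulfonate
Conditions: 2 M HCl, THF, rt
Reagents that add atoms: water, O
Why: Acetal hydrolysis; the alkenyl triflate is inert to aqueous acid and the β,γ-enone cannot move into conjugation across the quaternary carbon. Removing the ketal here spares the later acid-labile allylic carbinol.

Step 5
Reactants: 8 4-methylanisole
Product: 9 1-methoxy-4-methylcyclohexa-1,4-diene
Conditions: Li, NH3 (l), THF, t-BuOH, −78 → −33 °C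
Reagents that add atoms: none
Why: Birch reduction; both donor substituents end up on the remaining double bonds, giving the unconjugated 1,4-diene.

Step 6
Reactants: 9 1-methoxy-4-methylcyclohexa-1,4-diene
Product: 11 methyl (3Z)-4-methyl-6-oxohex-3-enoate, via methoxy hydroperoxide 10 (not isolated)
Conditions: O3 (1.0 equiv), CH2Cl2/MeOH, NaHCO3, −78 °C; Me2S, −78 °C → rt
Reagents that add atoms: ozone, [O-][O+]=O
Why: Ozonolysis of the more electron-rich enol-ether double bond gives the ester from the methoxy-bearing carbon and, after reduction of 10, the aldehyde from the other. The trisubstituted olefin keeps the Z geometry of the ring; 11 is used at once because it is a β,γ-unsaturated aldehyde.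

Step 7
Reactants: 7 2,6,6-trimethyl-5-oxocyclohex-1-en-1-yl trifluoromethanesulfonate; 11 methyl (3Z)-4-methyl-6-oxohex-3-enoate
Product: 13 methyl (3Z)-6-hydroxy-4-methyl-6-(2,6,6-trimethyl-5-oxocyclohex-1-en-1-yl)hex-3-enoate (racemic), via alkenylchromium dichloride 12 (not isolated)
Conditions: CrCl2 (4 equiv), NiCl2 (2 mol%), DMF, rt → 50 °C, slow addition of 11
Reagents that add atoms: none
Why: Nozaki–Hiyama–Kishi coupling; zerovalent nickel inserts into the C–OTf bond and hands the alkenyl group to trivalent chromium, which adds to aldehydes but not to the ketone or ester. The reagent is not basic, so the aldehyde is neither enolised nor isomerised.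

Step 8
Reactants: 13 methyl (3Z)-6-hydroxy-4-methyl-6-(2,6,6-trimethyl-5-oxocyclohex-1-en-1-yl)hex-3-enoate (racemic)
Product: 15 (3Z)-6-hydroxy-4-methyl-6-(2,6,6-trimethyl-5-oxocyclohex-1-en-1-yl)hex-3-enoic acid (racemic), via lithium carboxylate 14 (not isolated)
Conditions: LiOH·H2O, THF/H2O, 0 °C; then 0.5 M HCl to pH 4, 0 °C
Reagents that add atoms: lithium hydroxide, [Li+].[OH-]
Why: Ester saponification; in the cold any dienolate reprotonates at the α-carbon, so the β,γ Z olefin stays in place. Acidifying only to pH 4 spares the allylic carbinol; 15 is used without storage.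

Step 9
Reactants: 15 (3Z)-6-hydroxy-4-methyl-6-(2,6,6-trimethyl-5-oxocyclohex-1-en-1-yl)hex-3-enoic acid (racemic)
Product: 17 (8S,9R,10S)-3-oxo-13,14,15,16-tetranorlabd-5-en-12,8-olide, via allyl cation 16 (not isolated)
Conditions: imidodiphosphorimidate acid HN[P(=NSO2CF3)(O2C20H10Ar2)]2 (Ar = 3,5-(CF3)2C6H3; O2C20H10Ar2 = 3,3'-diaryl-1,1'-binaphthalene-2,2'-diolate; 5 mol%, enantiomer giving 17), CH2Cl2/(CF3)3COH, 5 Å molecular sieves, −40 °C
Reagents that add atoms: none
Why: Proposed new method: the acid protonates the C6 hydroxyl, water leaves, and allyl cation 16 (charge shared by C6 and C10) is held as a contact ion pair by the confined chiral anion; C9 of the Z olefin then bonds to the tertiary terminus C10, the carboxyl oxygen closes on C8 anti to the new bond, and the proton returns to the anion. The closest known reaction types are the acid cyclisation of monocyclic homofarnesic acids to sclareolide-type lactones, imidodiphosphorimidate-catalysed enantioselective polyene cyclisation, and the closure of a cisoid (neryl-type) allyl cation onto its far terminus. Ring B closes 6-endo at the olefin through a chair-like array with C20 pseudoaxial, keeping C5=C6 inside the new ring, and the γ-lactone closes 5-exo onto the C8 cation. C10 is set by the face of the cation that the anion leaves open, so by the catalyst alone, because ionisation erases the C6 centre and both enantiomers of 15 converge on one ion pair. C9 is set relative to C10 by the chair, in which the Z geometry places C11 axial and anti to C20. C8 is set by anti addition across the olefin and by the tether, which can only reach the face of C11 and so gives the cis lactone. The step needs face selection at C10 (confinement, helped by hydrogen bonding of the carboxyl group to the anion), attack at C10 and not C6 (the latter would form a four-membered ring) and ring closure faster than proton loss to a diene (non-basic anion, non-nucleophilic fluorinated alcohol, low temperature).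

Step 10
Reactants: 17 (8S,9R,10S)-3-oxo-13,14,15,16-tetranorlabd-5-en-12,8-olide
Product: 18 (3R,8S,9R,10S)-13,14,15,16-tetranorlabd-5-ene-3,8,12-triol
Conditions: LiAlH4, THF, −78 → 25 °C; Rochelle salt work-up
Reagents that add atoms: none
Why: Hydride reduction of the ketone and of the lactone to the 8,12-diol. At C3 the small hydride adds axially, from the face opposite the axial C4 methyl and C20, as in 4,4-dimethyl-3-oxo terpenoids, giving the equatorial hydroxyl cis to C20.

Step 11
Reactants: 18 (3R,8S,9R,10S)-13,14,15,16-tetranorlabd-5-ene-3,8,12-triol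
Product: 19 (3R,8S,9R,10S)-3,8,12-tris(triethylsilyloxy)-13,14,15,16-tetranorlabd-5-ene
Conditions: Et3SiOTf (4 equiv), 2,6-lutidine, CH2Cl2, −78 → 0 °C
Reagents that add atoms: triethylsilyl trifluoromethanesulfonate, CC[Si](CC)(CC)OS(=O)(=O)C(F)(F)F
Why: Silylation with a silyl triflate, reactive enough for the tertiary C8 hydroxyl; the three ethers differ widely in lability, which the later steps use.

Step 12
Reactants: 19 (3R,8S,9R,10S)-3,8,12-tris(triethylsilyloxy)-13,14,15,16-tetranorlabd-5-ene
Product: 21 (3R,5S,6R,8S,9R,10R)-3,8,12-tris(triethylsilyloxy)-13,14,15,16-tetranorlabdan-6-ol, via C6 alkylborane 20 (not isolated)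
Conditions: BH3·THF (3 equiv), THF, 0 → 25 °C; then 3 M NaOH, 30% H2O2, 0 °C → rt
Reagents that add atoms: hydrogen peroxide, OO
Why: Hydroboration–oxidation; boron goes to the less substituted C6 and hydrogen to C5 in a syn addition from the face opposite C20 and the axial C4 methyl, as with 4,4-dimethyl-Δ5 steroids. Oxidation with retention then gives the trans ring fusion and the equatorial C6 hydroxyl together.

Step 13
Reactants: 21 (3R,5S,6R,8S,9R,10R)-3,8,12-tris(triethylsilyloxy)-13,14,15,16-tetranorlabdan-6-ol
Product: 22 (3R,5S,6R,8S,9R,10R)-3,8-bis(triethylsilyloxy)-13,14,15,16-tetranorlabdane-6,12-diol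
Conditions: pyridinium p-toluenesulfonate (0.1 equiv), MeOH/CH2Cl2, −10 → 0 °C, stopped when 21 is consumed
Reagents that add atoms: none
Why: Acid-catalysed methanolysis of silyl ethers; the primary ether is cleaved much faster than the neopentyl secondary and the tertiary ones, a standard selective deprotection.

Step 14
Reactants: 22 (3R,5S,6R,8S,9R,10R)-3,8-bis(triethylsilyloxy)-13,14,15,16-tetranorlabdane-6,12-diol
Product: 23 (3R,5S,6R,8S,9R,10R)-12-iodo-3,8-bis(triethylsilyloxy)-13,14,15,16-tetranorlabdan-6-ol
Conditions: I2, PPh3, imidazole, CH2Cl2, 0 °C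
Reagents that add atoms: iodine, II
Why: Appel-type iodination; the primary hydroxyl is activated and displaced while the hindered equatorial C6 hydroxyl is left. Imidazole buffers the acid so the silyl ethers survive, and the silylated C8 oxygen cannot close the 8,12-ether.

Step 15
Reactants: 24 2-chlorobuta-1,3-diene (chloroprene)
Product: 25 buta-1,3-dien-2-ylmagnesium chloride
Conditions: Mg turnings, ZnCl2 (cat.), BrCH2CH2Br (activator), THF, reflux; used as a titrated solution
Reagents that add atoms: magnesium, [Mg]
Why: Grignard formation from the vinylic chloride, the established preparation of this dienyl reagent.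

Step 16
Reactants: 23 (3R,5S,6R,8S,9R,10R)-12-iodo-3,8-bis(triethylsilyloxy)-13,14,15,16-tetranorlabdan-6-ol; 25 buta-1,3-dien-2-ylmagnesium chloride
Product: 26 (3R,5S,6R,8S,9R,10R)-3,8-bis(triethylsilyloxy)labda-13(16),14-dien-6-ol
Conditions: 25 (3 equiv), Li2CuCl4 (5 mol%), THF, −30 → 0 °C
Reagents that add atoms: none
Why: Kochi copper-catalysed coupling of a primary alkyl iodide with a Grignard reagent, the standard route to 2-alkylbuta-1,3-dienes; the first equivalent of 25 only deprotonates the C6 hydroxyl.

Step 17
Reactants: 26 (3R,5S,6R,8S,9R,10R)-3,8-bis(triethylsilyloxy)labda-13(16),14-dien-6-ol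
Product: 27 (3R,5S,6R,8S,9R,10R)-3,8-bis(triethylsilyloxy)labda-13(16),14-dien-6-yl acetate
Conditions: Ac2O, 4-(dimethylamino)pyridine, pyridine, 25 → 40 °C
Reagents that add atoms: acetic anhydride, CC(=O)OC(C)=O
Why: Acylation under nucleophilic catalysis of the only free hydroxyl; the silyl ethers keep the more reactive C3 oxygen and the tertiary C8 oxygen out of play.

Step 18
Reactants: 27 (3R,5S,6R,8S,9R,10R)-3,8-bis(triethylsilyloxy)labda-13(16),14-dien-6-yl acetate
Product: 28 (3R,5S,6R,8S,9R,10R)-3,8-dihydroxylabda-13(16),14-dien-6-yl acetate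
Conditions: HF·pyridine, pyridine, THF, 0 → 25 °C
Reagents that add atoms: none
Why: Fluoride-driven cleavage of both triethylsilyl ethers in a buffered, weakly acidic medium; no alkoxide forms, so the acetate neither migrates nor is cleaved, and the diene and tertiary alcohol are left alone.

## Compound list

1 | 2,2-dimethylcyclohexane-1,3-dione | CC1(C)C(=O)CCCC1=O | starting material
2 | 6,6-dimethyl-1,4-dioxaspiro[4.5]decan-7-one | CC1(C)C(=O)CCCC12OCCO2 | intermediate
3 | lithium 6,6-dimethyl-1,4-dioxaspiro[4.5]dec-7-en-7-olate | [Li]OC1=CCCC2(OCCO2)C1(C)C | intermediate (not isolated)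
4 | 6,6,8-trimethyl-1,4-dioxaspiro[4.5]decan-7-one (racemic) | CC1CCC2(OCCO2)C(C)(C)C1=O | intermediate
5 | potassium 6,6,8-trimethyl-1,4-dioxaspiro[4.5]dec-7-en-7-olate | [K]OC1=C(C)CCC2(OCCO2)C1(C)C | intermediate (not isolated)
6 | 6,6,8-trimethyl-1,4-dioxaspiro[4.5]dec-7-en-7-yl trifluoromethanesulfonate | CC1=C(OS(=O)(=O)C(F)(F)F)C(C)(C)C2(OCCO2)CC1 | intermediate
7 | 2,6,6-trimethyl-5-oxocyclohex-1-en-1-yl trifluoromethanesulfonate | CC1=C(OS(=O)(=O)C(F)(F)F)C(C)(C)C(=O)CC1 | intermediate
8 | 4-methylanisole | COc1ccc(C)cc1 | starting material
9 | 1-methoxy-4-methylcyclohexa-1,4-diene | COC1=CCC(C)=CC1 | intermediate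
10 | methyl (3Z)-6-hydroperoxy-6-methoxy-4-methylhex-3-enoate | COC(=O)C/C=C(/C)CC(OC)OO | intermediate (not isolated)
11 | methyl (3Z)-4-methyl-6-oxohex-3-enoate | COC(=O)C/C=C(/C)CC=O | intermediate
12 | (2,6,6-trimethyl-5-oxocyclohex-1-en-1-yl)chromium dichloride | CC1=C([Cr](Cl)Cl)C(C)(C)C(=O)CC1 | intermediate (not isolated)
13 | methyl (3Z)-6-hydroxy-4-methyl-6-(2,6,6-trimethyl-5-oxocyclohex-1-en-1-yl)hex-3-enoate (racemic) | COC(=O)C/C=C(/C)CC(O)C1=C(C)CCC(=O)C1(C)C | intermediate
14 | lithium (3Z)-6-hydroxy-4-methyl-6-(2,6,6-trimethyl-5-oxocyclohex-1-en-1-yl)hex-3-enoate (racemic) | [Li+].[O-]C(=O)C/C=C(/C)CC(O)C1=C(C)CCC(=O)C1(C)C | intermediate (not isolated)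
15 | (3Z)-6-hydroxy-4-methyl-6-(2,6,6-trimethyl-5-oxocyclohex-1-en-1-yl)hex-3-enoic acid (racemic) | OC(=O)C/C=C(/C)CC(O)C1=C(C)CCC(=O)C1(C)C | intermediate
16 | allyl cation of 15 after loss of water from C6, charge shared by C6 and C10, drawn with the charge on C10; paired with the catalyst anion | OC(=O)C/C=C(/C)CC=C1C(C)(C)C(=O)CC[C+]1C | intermediate (not isolated)
17 | (8S,9R,10S)-3-oxo-13,14,15,16-tetranorlabd-5-en-12,8-olide (cis-fused γ-lactone, C11 anti to C20) | O=C1C[C@@H]2[C@]3(C)CCC(=O)C(C)(C)C3=CC[C@]2(C)O1 | intermediate
18 | (3R,8S,9R,10S)-13,14,15,16-tetranorlabd-5-ene-3,8,12-triol | OCC[C@@H]1[C@]2(C)CC[C@@H](O)C(C)(C)C2=CC[C@]1(C)O | intermediate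
19 | (3R,8S,9R,10S)-3,8,12-tris(triethylsilyloxy)-13,14,15,16-tetranorlabd-5-ene | CC[Si](CC)(CC)OCC[C@@H]1[C@]2(C)CC[C@@H](O[Si](CC)(CC)CC)C(C)(C)C2=CC[C@]1(C)O[Si](CC)(CC)CC | intermediate
20 | C6 borane adduct of 19: 6-boranyl-3,8,12-tris(triethylsilyloxy)-13,14,15,16-tetranorlabdane, boron on C6 and hydrogen on C5 both anti to C20 | CC[Si](CC)(CC)OCC[C@@H]1[C@]2(C)CC[C@@H](O[Si](CC)(CC)CC)C(C)(C)[C@H]2[C@H](B)C[C@]1(C)O[Si](CC)(CC)CC | intermediate (not isolated)
21 | (3R,5S,6R,8S,9R,10R)-3,8,12-tris(triethylsilyloxy)-13,14,15,16-tetranorlabdan-6-ol | CC[Si](CC)(CC)OCC[C@@H]1[C@]2(C)CC[C@@H](O[Si](CC)(CC)CC)C(C)(C)[C@H]2[C@H](O)C[C@]1(C)O[Si](CC)(CC)CC | intermediate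
22 | (3R,5S,6R,8S,9R,10R)-3,8-bis(triethylsilyloxy)-13,14,15,16-tetranorlabdane-6,12-diol | OCC[C@@H]1[C@]2(C)CC[C@@H](O[Si](CC)(CC)CC)C(C)(C)[C@H]2[C@H](O)C[C@]1(C)O[Si](CC)(CC)CC | intermediate
23 | (3R,5S,6R,8S,9R,10R)-12-iodo-3,8-bis(triethylsilyloxy)-13,14,15,16-tetranorlabdan-6-ol | ICC[C@@H]1[C@]2(C)CC[C@@H](O[Si](CC)(CC)CC)C(C)(C)[C@H]2[C@H](O)C[C@]1(C)O[Si](CC)(CC)CC | intermediate
24 | 2-chlorobuta-1,3-diene (chloroprene) | C=CC(Cl)=C | starting material
25 | buta-1,3-dien-2-ylmagnesium chloride | C=CC(=C)[Mg]Cl | intermediate
26 | (3R,5S,6R,8S,9R,10R)-3,8-bis(triethylsilyloxy)labda-13(16),14-dien-6-ol | C=CC(=C)CC[C@@H]1[C@]2(C)CC[C@@H](O[Si](CC)(CC)CC)C(C)(C)[C@H]2[C@H](O)C[C@]1(C)O[Si](CC)(CC)CC | intermediate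
27 | (3R,5S,6R,8S,9R,10R)-3,8-bis(triethylsilyloxy)labda-13(16),14-dien-6-yl acetate | C=CC(=C)CC[C@@H]1[C@]2(C)CC[C@@H](O[Si](CC)(CC)CC)C(C)(C)[C@H]2[C@H](OC(C)=O)C[C@]1(C)O[Si](CC)(CC)CC | intermediate
28 | (3R,5S,6R,8S,9R,10R)-3,8-dihydroxylabda-13(16),14-dien-6-yl acetate (CNP0351600.2) | C=CC(=C)CC[C@@H]1[C@]2(C)CC[C@@H](O)C(C)(C)[C@H]2[C@H](OC(C)=O)C[C@]1(C)O | target

## Step count and risks

Total: 18 steps. Longest linear sequence: 15 steps from 1 (steps 1–4, 7–14, 16–18); steps 5–6 and step 15 are side branches.

**Step 9 (key step, proposed new method).**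
- What may go wrong: proton loss from C1 or C7 of cation 16 may outrun the strained closure of the cisoid allyl unit. The two enantiomers of 15 may fail to converge if the olefin assists ionisation, so that the old C6 centre and not the anion chooses the face of C10. Face discrimination by the anion may simply be low for a twisted, delocalised cation.
- Fallback (known chemistry, from 15 back to 17): 15 is cyclised with an achiral acid under the conditions of allylic-alcohol-initiated polyene cyclisations (CF3CO2H, CH2Cl2, −78 °C). This should give 17 together with its mirror image, ent-17 F1. The two are separated by preparative chromatography on a chiral stationary phase, and the route continues from 17.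

**Step 7.**
- What may go wrong: insertion of nickel into the tetrasubstituted triflate flanked by a quaternary carbon may be slow, leaving aldehyde 11 time to isomerise into conjugation or self-condense.
- Fallback (from 4 back to 13): ketone 4 is condensed with 2,4,6-tri(propan-2-yl)benzenesulfonohydrazide to the hydrazone N'-(6,6,8-trimethyl-1,4-dioxaspiro[4.5]decan-7-ylidene)-2,4,6-tri(propan-2-yl)benzenesulfonohydrazide F2. Shapiro fragmentation with n-BuLi, transmetalation with CeCl3 and addition to 11 at −78 °C then give the ketal hydroxy ester methyl (3Z)-6-hydroxy-4-methyl-6-(6,6,8-trimethyl-1,4-dioxaspiro[4.5]dec-7-en-7-yl)hex-3-enoate F3. The ketal is removed with pyridinium p-toluenesulfonate in wet acetone to reach 13.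

**Step 12.**
- What may go wrong: facial selectivity may be poor. Ring B of the octalin can flip, and the wanted face carries the axial C9 chain, so part of the borane may add syn to C20 and give the cis-fused C5,C6 diastereomer.
- Fallback (from 19 back to 21): C5 and C6 are set under thermodynamic control.
  - The unseparated hydroboration product, 21 together with (3R,5R,6S,8S,9R,10R)-3,8,12-tris(triethylsilyloxy)-13,14,15,16-tetranorlabdan-6-ol F4, is oxidised with Dess–Martin periodinane.
  - The cis-fused ketone (3R,5R,8S,9R,10S)-3,8,12-tris(triethylsilyloxy)-13,14,15,16-tetranorlabdan-6-one F5 is epimerised at C5 with 1,8-diazabicyclo[5.4.0]undec-7-ene in toluene to the trans-fused ketone (3R,5S,8S,9R,10S)-3,8,12-tris(triethylsilyloxy)-13,14,15,16-tetranorlabdan-6-one F6.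
  - Dissolving-metal reduction (Li, NH3, THF, MeOH, −78 °C) should then give the more stable equatorial alcohol 21.

**Step 16.**
- What may go wrong: the dienyl Grignard reagent may lose titre through polymerisation, and transfer of the sp2 group may be slow enough for reduction or elimination of the iodide to compete.
- Fallback (from 23 back to 26): the iodide is displaced with lithium acetylide–ethylenediamine complex in DMSO to give the terminal alkyne (3R,5S,6R,8S,9R,10R)-3,8-bis(triethylsilyloxy)-15,16-dinorlabd-13-yn-6-ol F7. Cross enyne metathesis with ethylene (1 atm) and the second-generation Grubbs catalyst RuCl2(=CHPh)(PCy3)(H2IMes) in toluene then turns the alkyne into the 2-substituted butadiene 26.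

## Further compounds

F1 | step 9 | ent-17, (8R,9S,10R)-3-oxo-13,14,15,16-tetranorlabd-5-en-12,8-olide | O=C1C[C@H]2[C@@]3(C)CCC(=O)C(C)(C)C3=CC[C@@]2(C)O1
F2 | step 7 | N'-(6,6,8-trimethyl-1,4-dioxaspiro[4.5]decan-7-ylidene)-2,4,6-tri(propan-2-yl)benzenesulfonohydrazide (racemic) | CC1CCC2(OCCO2)C(C)(C)C1=NNS(=O)(=O)c1c(C(C)C)cc(C(C)C)cc1C(C)C
F3 | step 7 | methyl (3Z)-6-hydroxy-4-methyl-6-(6,6,8-trimethyl-1,4-dioxaspiro[4.5]dec-7-en-7-yl)hex-3-enoate (racemic) | COC(=O)C/C=C(/C)CC(O)C1=C(C)CCC2(OCCO2)C1(C)C
F4 | step 12 | (3R,5R,6S,8S,9R,10R)-3,8,12-tris(triethylsilyloxy)-13,14,15,16-tetranorlabdan-6-ol (C5,C6 diastereomer of 21) | CC[Si](CC)(CC)OCC[C@@H]1[C@]2(C)CC[C@@H](O[Si](CC)(CC)CC)C(C)(C)[C@@H]2[C@@H](O)C[C@]1(C)O[Si](CC)(CC)CC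
F5 | step 12 | (3R,5R,8S,9R,10S)-3,8,12-tris(triethylsilyloxy)-13,14,15,16-tetranorlabdan-6-one (cis-fused) | CC[Si](CC)(CC)OCC[C@@H]1[C@]2(C)CC[C@@H](O[Si](CC)(CC)CC)C(C)(C)[C@@H]2C(=O)C[C@]1(C)O[Si](CC)(CC)CC
F6 | step 12 | (3R,5S,8S,9R,10S)-3,8,12-tris(triethylsilyloxy)-13,14,15,16-tetranorlabdan-6-one (trans-fused) | CC[Si](CC)(CC)OCC[C@@H]1[C@]2(C)CC[C@@H](O[Si](CC)(CC)CC)C(C)(C)[C@H]2C(=O)C[C@]1(C)O[Si](CC)(CC)CC
F7 | step 16 | (3R,5S,6R,8S,9R,10R)-3,8-bis(triethylsilyloxy)-15,16-dinorlabd-13-yn-6-ol | C#CCC[C@@H]1[C@]2(C)CC[C@@H](O[Si](CC)(CC)CC)C(C)(C)[C@H]2[C@H](O)C[C@]1(C)O[Si](CC)(CC)CC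
A1 | alternative 1 | 3-(tert-butyldimethylsilyloxy)-12-(4-methoxybenzyloxy)-13,14,15,16-tetranorlabd-8(17)-en-6-ol, configured as the target at C3, C5, C6, C9 and C10 | COc1ccc(COCC[C@@H]2[C@]3(C)CC[C@@H](O[Si](C)(C)C(C)(C)C)C(C)(C)[C@H]3[C@H](O)CC2=C)cc1
A2 | alternative 2 | (1S,5S)-verbenone, (1S,5S)-4,6,6-trimethylbicyclo[3.1.1]hept-3-en-2-one | C1=C(C)[C@@H]2C[C@H](C1=O)C2(C)C
A3 | alternative 2 | tert-butyl [4-(2-(1,3-dioxolan-2-yl)ethyl)-4,6,6-trimethyl-2-oxobicyclo[3.1.1]heptan-3-yl]acetate, both new groups anti to the gem-dimethyl bridge | CC(C)(C)OC(=O)C[C@@H]1[C@](C)(CCC2OCCO2)[C@@H]3C[C@H](C1=O)C3(C)C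
A4 | alternative 3 | 6-(tert-butyldimethylsilyloxy)-3-hydroxy-13,14,15,16-tetranorlabdan-12,8-olide, configured as the target at C3, C5, C6, C8, C9 and C10 | O=C1C[C@@H]2[C@]3(C)CC[C@@H](O)C(C)(C)[C@H]3[C@H](O[Si](C)(C)C(C)(C)C)C[C@]2(C)O1
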